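Atom numbers of the target are used for every compound: ring A is C1–C2–C3–C4–C5–C10, ring B is C5–C6–C7–C8–C9–C10, C14 is the carbon on C10, C15 the methyl on C4, C11–C13 the isopropenyl group on C7. The face of the bicycle that carries C14 is called β, the other α.

## The problem

The target 32 is a trans-fused Δ3-octalin of the eudesmane type whose rings meet at a quaternary C10; this carbon carries the hydroxymethyl carbon C14 and is flanked by two oxygenated carbons, C1 and C9. Six stereocentres must be set: O1 and O2 are cis on the β face, H5 is α, and the C7 isopropenyl and C9 acetoxy groups are both axial on the α face, 1,3 to each other. C1 and C2 can be bought as a sugar diol and can direct C10; C10 and C5 must be made together to secure the trans fusion; the rigid decalin then lets C5/C10 control C7 (axial conjugate addition) and C7/C10 control C9 (hydride from the equatorial side). Four hydroxyls end in four different states (senecioate on O1, acetates on O2 and O9, free O14), and O14 sits 1,3 to both O1 and O9, so base-induced acyl migration, deconjugation of the enoate, ionisation of the allylic C2 acetate and attack on the two alkenes exclude a rough end game. While the skeleton is built, C14 is a carboxyl carbon β to the C9 carbonyl at a quaternary centre, a pattern open to retro-Claisen cleavage and decarboxylation. The enabling feature is the array C14(carboxyl)–C10–C5–C4=C3, a γ,δ-unsaturated acid and hence the retron of an ester-enolate Claisen rearrangement. Because C3 is tied back to C10 through C2 and C1 inside ring A, the allylic oxygen on C3 and C14 belong to one δ-lactone, and the rearrangement becomes the contraction of a sugar lactone to ring A.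

## Retrosynthesis

**Ester pattern (32 back to 25).** The bonds cut last are the three acyl–oxygen bonds and the O14–Si bond: 32 from silyl ether 31, then C1 alcohol 30, diol 28, acetonide 27, C9 alcohol 26 and 9,14-diol 25. C14 must be reduced before any ester exists, so it is silylated and freed at the very end under acidic fluoride. The cis-1,2-diol is told apart not by selective acylation but by a cyclic orthoacetate that opens to the ester of the axial oxygen (O2). Carrying two different protecting groups on O1 and O2 from the sugar would avoid this but costs more steps early. The precursor 25 has no ester and only one protecting group. The forward steps must acylate two hindered secondary alcohols without acyl migration.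

**C7 and C9 (25 back to 22).** The C9–H and C14–H bonds and the C7–C11 bond are cut: 25 comes from keto ester 23, and 23 from enone 22 by conjugate addition. Placing the isopropenyl group on the acyclic chain before ring closure would create a stereocentre with nothing to control it, whereas on the trans-decalin enone axial attack is dictated by the ring. This removes two stereocentres and leaves a bicyclic enone ester. The forward steps need axial cuprate delivery and equatorial hydride delivery.

**Ring B (22 back to 18).** The C7–C8 bond is cut: enone 22 arises from β-methoxy ketone 21, formed when the C9 silyl enol ether of 18 adds to the oxocarbenium ion of the C7 dimethyl acetal. A base-mediated aldol condensation of a keto aldehyde would make the same bond, but nucleophilic base threatens the quaternary β-keto ester, and the silyl enol ether is delivered free of charge by the key step. The precursor 18 is monocyclic. The two arms must be trans on ring A so that closure is trans.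

**Ring A (18 back to 15), the key cut.** The C5–C10 bond is cut and the C3=C4 alkene moved back to C4=C5, with C14 rejoined to O–C3: cyclohexene 18 comes from the bis-silyl dienolate 17 of 3-acetyl lactone 15. The neighbouring cuts, alkylation or acylation of a preformed ring A at C10, or a cycloaddition across C5–C10, would each need separate control of C5 and C10. The sigmatropic cut derives both from one carbinol centre (C3) and one alkene geometry. The precursor 15 has three stereocentres (C1, C2, C3), none quaternary. The forward reaction needs clean formation of the cyclic ketene acetal and a boat transition state.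

**Acetyl group and lactone (15 back to 12).** The C9–C10 bond is cut (C-acylation of the enolate of lactone 13), then the lactone C14–O bond (cyclisation of δ-hydroxy N-methoxy-N-methylamide 12). The acetyl group enters last because the configuration at C10 is irrelevant, which removes any need for selectivity. Lactone 13 is a simple sugar lactone carrying the side chain.

**Side chain (12 back to 10 and 5).** The C3–C4 bond is cut: alkenyllithium 11, from E iodide 5, adds to α-alkoxy aldehyde 10. An olefination of a C3 ketone would also give the E alkene but needs an extra reduction to set C3; direct Felkin–Anh addition sets C3 and joins the fragments in one step. Iodide 5 comes from alkyne 3 by hydrozirconation and iodination, and 3 from alkyne 1 by methylation. The forward step must favour the 2,3-anti alcohol.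

**Sugar (10 back to 6).** Aldehyde 10 comes from hydroxy amide 9, lactone 8, lactol acetonide 7 and 2-deoxy-L-ribose 6, whose C1–C5 become C14, C10, C1, C2 and C3 and whose C3/C4 diol supplies O1 and O2 with the right absolute configuration. The pyranose form offers only one vicinal diol, so the acetonide goes where it is needed. Opening the lactone with an aluminium amide frees the primary hydroxyl for oxidation while C14 stays at the carboxyl level.

## Roads not taken

**Alternative 1:** The cut runs through ring B at C9–C10 and C5–C6. A Diels–Alder reaction of methyl 1,4-benzoquinone-2-carboxylate A1 with (E)-1-(tert-butyldimethylsilyloxy)buta-1,3-diene A2 would give the cis-fused endo adduct A3.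
- Merits: A3 already holds the quaternary C10 with its ester (C14), the C9 oxygen on the correct side relative to C14, and carbonyls at C1 and C4. Two simple achiral partners reach a decalin in one step, which is clearly shorter than the chosen route, where ring B closes only at step 11.
- Weak points for 32: A3 is cis-fused, so C5 must be epimerised through an enedione that can also enolise towards a hydroquinone. C2 has no oxygen and C4 no methyl, so ring A would need methyl addition at C4, allylic transposition to C2 and two reductions. The C7=C8 alkene is unactivated, so the isopropenyl group could enter only after the C9 oxygen is oxidised to the enone, which discards the one centre the cycloaddition set well. Absolute configuration would need external asymmetric induction on a very reactive dienophile.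
- Comparison: the chosen plan spends more steps before the first ring closes. Against that it brings C1 and C2 with oxygen and absolute configuration from the sugar, sets C5 and C10 together in the trans relationship, and needs no redox correction of ring A.

**Alternative 2:** The cut is at C1–C2 and C5–C10. An intramolecular Diels–Alder reaction of the acyclic triene A4 (silyloxydiene C2=C3–C4=C5, tethered through C6–C8 to the silylmethylidene β-keto ester C1=C10) would give the trans-fused octalin A5.
- Merits: both rings and four stereocentres (C1, C2, C5, C10) form in one step, with C3=C4, C15, the C9 ketone and the C14 ester in place. In bonds per step this is better than the chosen plan.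
- Weak points for 32: A4 is achiral, so absolute control needs an outside chiral influence on a substrate with an acid-labile silyloxydiene. The configuration at C1 depends on the geometry of a doubly activated alkylidene that isomerises easily and on an endo/exo choice that the short tether does not fix. The trans fusion is only one possible outcome. The C1 silyl group must be oxidised by a Fleming–Tamao sequence whose electrophilic step competes with the C3=C4 alkene and the allylic silyl ether. Ring B arrives saturated at C7/C8, so a dehydrogenation is needed before the isopropenyl addition.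
- Comparison: the chosen plan cannot match the bond count of this step. It sets against it a stereospecific key step, C1/C2 oxygens already at the right level, and a C9 enone delivered directly by ring closure.

**Alternative 3:** The cut is at C1–C2. A pinacol-type coupling with SmI2 (divalent samarium) of dialdehyde A6, which has the C1 aldehyde on C10 and the (Z)-enal on C5 of a finished ring B, would give the cis-diol A7.
- Merits: the diol forms late with both carbinol centres, chelation to samarium favours cis, and the hydroxyls are free at once. In that respect it equals or betters the chosen end game, which needs an acetonide cleavage before the diol can be differentiated.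
- Weak points for 32: A6 already contains C5, C7, C9 and the quaternary C10 with two differentiated one-carbon arms, so the hardest part of the problem is moved, unsolved, into its preparation. The ketyl of an enal is delocalised and may couple at the β-carbon or be reduced. The (Z)-enal can isomerise to the E form, which cannot close. The face the diol takes relative to C14 rests on a chelate of uncertain preference.
- Comparison: the chosen plan makes C10 and ring A in one stereospecific step and avoids a late, face-ambiguous coupling; it pays with two extra protecting-group operations.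

Key step: step 10

Assumption: 4,4-dimethoxybut-1-yne (1) is treated as a catalogue alkyne; if it had to be made, propargyl bromide, aluminium and trimethyl orthoformate give it in one step.

## Route

Step 1
Reactants: 1 4,4-dimethoxybut-1-yne
Product: 3 5,5-dimethoxypent-2-yne, via lithium acetylide 2 (not isolated)
Conditions: n-BuLi, THF, −78 °C; MeI, −78 °C → rt
Reagents that add atoms: iodomethane, CI
Why: Deprotonation of the terminal alkyne and SN2 methylation of the acetylide; the acetal is inert to base. The new methyl group becomes C15.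

Step 2
Reactants: 3 5,5-dimethoxypent-2-yne
Product: 5 (2E)-2-iodo-5,5-dimethoxypent-2-ene, via alkenylzirconocene 4 (not isolated)
Conditions: Cp2Zr(H)Cl (1.5 equiv), THF, rt → 40 °C; I2, THF, 0 °C
Reagents that add atoms: iodine, II
Why: Syn hydrozirconation of the internal alkyne; the slight excess of Cp2Zr(H)Cl equilibrates the regioisomers towards zirconium on the less hindered, methyl-bearing carbon. Iodinolysis with retention gives the E iodide (iodine cis to H).

Step 3
Reactants: 6 2-deoxy-L-ribose
Product: 7 2-deoxy-3,4-O-isopropylidene-L-ribopyranose (anomer mixture)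
Conditions: 2-methoxypropene, pyridinium p-toluenesulfonate (cat.), EtOAc, 0 °C → rt
Reagents that add atoms: 2-methoxypropene, C=C(C)OC
Why: Kinetic acetonation of the pyranose form, whose only vicinal diol is the cis O3/O4 pair; the lactol keeps C1 and C5 of the sugar differentiated.

Step 4
Reactants: 7 2-deoxy-3,4-O-isopropylidene-L-ribopyranose
Product: 8 2-deoxy-3,4-O-isopropylidene-L-ribono-1,5-lactone
Conditions: PhI(OAc)2, 2,2,6,6-tetramethylpiperidin-1-oxyl (cat.), CH2Cl2, rt
Reagents that add atoms: none
Why: Oxoammonium-catalysed oxidation of a lactol to the δ-lactone; the near-neutral medium spares the acetonide.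

Step 5
Reactants: 8 2-deoxy-3,4-O-isopropylidene-L-ribono-1,5-lactone
Product: 9 (3R,4S)-5-hydroxy-3,4-(isopropylidenedioxy)-N-methoxy-N-methylpentanamide
Conditions: MeNH(OMe)·HCl, Me3Al, CH2Cl2, 0 °C → rt; aq. KNaC4H4O6
Reagents that add atoms: N,O-dimethylhydroxylamine hydrochloride, CNOC.Cl
Why: Aminolysis of the lactone by the aluminium amide made from Me3Al, a reagent too weakly basic to eliminate the β-oxygen. It frees the primary hydroxyl and leaves C14 as an acyl group that tolerates the next two steps; 9 is used at once because it can relactonise.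

Step 6
Reactants: 9 (3R,4S)-5-hydroxy-3,4-(isopropylidenedioxy)-N-methoxy-N-methylpentanamide
Product: 10 (3R,4R)-3,4-(isopropylidenedioxy)-N-methoxy-N-methyl-5-oxopentanamide
Conditions: Dess–Martin periodinane, NaHCO3, CH2Cl2, 0 °C → rt
Reagents that add atoms: none
Why: Dess–Martin oxidation of the primary alcohol under buffer; the α-alkoxy aldehyde is configurationally labile and is used crude.

Step 7
Reactants: 5 (2E)-2-iodo-5,5-dimethoxypent-2-ene; 10 (3R,4R)-3,4-(isopropylidenedioxy)-N-methoxy-N-methyl-5-oxopentanamide
Product: 12 (3R,4S,5S,6E)-5-hydroxy-3,4-(isopropylidenedioxy)-N,9,9-trimethoxy-N,6-dimethylnon-6-enamide, via alkenyllithium 11 (not isolated)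
Conditions: t-BuLi (2 equiv), Et2O, −78 °C; add 10 in THF, −78 °C; aq. NH4Cl
Reagents that add atoms: none
Why: Iodine–lithium exchange with retention of alkene geometry, then addition to the aldehyde, which is far more electrophilic than the amide at −78 °C. Felkin–Anh attack anti to the α-oxygen (O2) should favour the 2,3-anti alcohol, which sets C3 (S).

Step 8
Reactants: 12 (3R,4S,5S,6E)-5-hydroxy-3,4-(isopropylidenedioxy)-N,9,9-trimethoxy-N,6-dimethylnon-6-enamide
Product: 13 (5S)-5-C-[(2E)-5,5-dimethoxypent-2-en-2-yl]-2-deoxy-3,4-O-isopropylidene-L-ribono-1,5-lactone (alkenyl group trans to the acetonide)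
Conditions: pyridinium p-toluenesulfonate (cat.), PhMe, 60 °C
Reagents that add atoms: none
Why: Acid-catalysed intramolecular acyl substitution (6-exo-trig) of the N-methoxy-N-methylamide by the C3 hydroxyl; volatile MeNH(OMe) leaves and drives the lactonisation. A weak acid without water or alcohol should leave both acetals intact.

Step 9
Reactants: 13 (5S)-5-C-[(2E)-5,5-dimethoxypent-2-en-2-yl]-2-deoxy-3,4-O-isopropylidene-L-ribono-1,5-lactone
Product: 15 2-C-acetyl derivative of lactone 13 (acetyl on C10; epimers plus enol), via lithium enolate 14 (not isolated)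
Conditions: LiN(SiMe3)2 (2.1 equiv), THF, −78 °C; AcCl, −78 °C; AcOH
Reagents that add atoms: acetyl chloride, CC(=O)Cl
Why: Claisen-type C-acylation of a lithium lactone enolate with an acid chloride at low temperature; the second equivalent of base takes up the acidic product. The configuration at C10 does not matter because step 10 erases it.

Step 10
Reactants: 15 2-C-acetyl derivative of lactone 13
Product: 18 trimethylsilyl 1β,2β-(isopropylidenedioxy)-5β-(2,2-dimethoxyethyl)-4-methyl-10α-[1-(trimethylsilyloxy)vinyl]cyclohex-3-ene-10β-carboxylate, via silyl enol ether 16 (not isolated), via bis-silyl dienol ether 17 (not isolated)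
Conditions: Me3SiCl, Et3N, THF, 0 °C → rt, filter; LiN(i-Pr)2, Me3SiCl, THF, −78 °C; then PhMe, 90 °C
Reagents that add atoms: chlorotrimethylsilane, C[Si](C)(C)Cl
Why: Soft enolisation gives the C9 silyl enol ether 16, whose only acidic position left is the C8 methyl; LiN(i-Pr)2 removes a C8 proton and the dienolate is silylated on the lactone oxygen to give 17, a cyclic silyl ketene acetal (C10=C14) bearing a 1-silyloxyvinyl group on C10. On warming, 17 undergoes the Ireland–Claisen rearrangement C10=C14–O–C3–C4=C5 → C14(=O)–C10–C5–C4=C3; the closest known reactions are the thermal ring contraction of silyl ketene acetals of 6-alkenyl δ-lactones to cyclohex-3-enecarboxylic silyl esters and, for the acyl substituent, the dienolate (Carroll-type) Claisen rearrangement of allyl β-keto esters. Ring A is closed by the new C5–C10 σ bond of the suprafacial [3,3] shift: since C10 and C3 are already linked by C1–C2, the six reacting atoms must adopt a boat held like a bicyclo[2.2.2]octane, and the lactone oxygen leaves the ring as the silyl carboxylate (a ring contraction, so no Baldwin mode applies). At C10, C5 can reach the ketene-acetal carbon only on the lactone face that carries the alkenyl group, which is the face opposite the acetonide, so C14 ends cis to O1 and O2 and the C9 group trans. At C5, chirality passes suprafacially from C3 across the E alkene while the forming ring holds C2 cis to C5, which puts the C6 arm cis to C14 and H5 trans. The step needs γ-deprotonation instead of β-elimination of O1, and a shift faster than decay of the diene; the first silylation removes the C10 proton, the dienolate is trapped at −78 °C with Me3SiCl present, and the tether leaves the boat as the only pericyclic path. Both C10 epimers of 15 and both geometries of 16 converge on 17, the C9 silyl enol ether and the C7 acetal come through untouched, and 18 is concentrated and used crude.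

Step 11
Reactants: 18 trimethylsilyl 1β,2β-(isopropylidenedioxy)-5β-(2,2-dimethoxyethyl)-4-methyl-10α-[1-(trimethylsilyloxy)vinyl]cyclohex-3-ene-10β-carboxylate
Product: 21 methyl 1β,2β-(isopropylidenedioxy)-7-methoxy-9-oxo-11,12,13-trinor-5αH-eudesm-3-en-14-oate (C7 epimers), via silyl ester 19 (not isolated), via keto acid 20 (not isolated)
Conditions: Me3SiOTf (10 mol %), CH2Cl2, −78 °C; 2,6-lutidine, MeOH; Me3SiCHN2, PhMe–MeOH, 0 °C
Reagents that add atoms: (trimethylsilyl)diazomethane, C[Si](C)(C)C=[N+]=[N-]
Why: Intramolecular Mukaiyama aldol-type addition of the C9 silyl enol ether to the oxocarbenium ion of the C7 dimethyl acetal (6-(enolendo)-exo-trig) closes ring B; the fusion is trans because the two arms are trans-diequatorial on ring A. Methanolysis of the silyl ester and immediate cold methylation keep the β-keto acid from decarboxylating.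

Step 12
Reactants: 21 methyl 1β,2β-(isopropylidenedioxy)-7-methoxy-9-oxo-11,12,13-trinor-5αH-eudesm-3-en-14-oate
Product: 22 methyl 1β,2β-(isopropylidenedioxy)-9-oxo-11,12,13-trinor-5αH-eudesma-3,7-dien-14-oate
Conditions: DBU, PhMe, 60 °C
Reagents that add atoms: none
Why: E1cB loss of methanol from the β-methoxy ketone; the amidine base is non-nucleophilic and so cannot open the quaternary β-keto ester by retro-Claisen attack at C9.

Step 13
Reactants: 22 methyl 1β,2β-(isopropylidenedioxy)-9-oxo-11,12,13-trinor-5αH-eudesma-3,7-dien-14-oate
Product: 23 methyl 1β,2β-(isopropylidenedioxy)-9-oxo-5αH-eudesma-3,11-dien-14-oate (7α-isopropenyl)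
Conditions: CH2=C(CH3)MgBr, CuBr·SMe2 (20 mol %), THF, −78 → −30 °C; aq. NH4Cl
Reagents that add atoms: isopropenylmagnesium bromide, C=C(C)[Mg]Br
Why: Copper-catalysed conjugate addition of the Grignard reagent. Stereoelectronic axial attack on the half-chair enone of the trans-decalin, anti to the C5–C4 bond, places the isopropenyl group α (axial, cis to H5, trans to C14).

Step 14
Reactants: 23 methyl 1β,2β-(isopropylidenedioxy)-9-oxo-5αH-eudesma-3,11-dien-14-oate
Product: 25 1β,2β-(isopropylidenedioxy)-5αH-eudesma-3,11-diene-9α,14-diol (7α-isopropenyl), via lithium alkoxide 24 (not isolated)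
Conditions: Li(s-Bu)3BH, THF, −78 °C; then LiAlH4, −78 → 0 °C; aq. KNaC4H4O6
Reagents that add atoms: none
Why: The bulky borohydride should attack C9 from the equatorial side because the axial approach is blocked by the axial C7 isopropenyl group and H5 (the 3,3,5-trimethylcyclohexanone pattern), giving the axial 9α-alcohol. LiAlH4 then reduces the neopentyl methyl ester to the C14 alcohol in the same flask.

Step 15
Reactants: 25 1β,2β-(isopropylidenedioxy)-5αH-eudesma-3,11-diene-9α,14-diol
Product: 26 14-(tert-butyldiphenylsilyloxy)-1β,2β-(isopropylidenedioxy)-5αH-eudesma-3,11-dien-9α-ol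
Conditions: t-BuPh2SiCl, imidazole, DMF, rt → 40 °C
Reagents that add atoms: tert-butyl(chloro)diphenylsilane, CC(C)(C)[Si](Cl)(c1ccccc1)c1ccccc1
Why: Silylation of the primary C14 hydroxyl in preference to the axial, doubly flanked C9 hydroxyl. This silyl ether is chosen because it survives the acid of steps 17 and 18.

Step 16
Reactants: 26 14-(tert-butyldiphenylsilyloxy)-1β,2β-(isopropylidenedioxy)-5αH-eudesma-3,11-dien-9α-ol
Product: 27 14-(tert-butyldiphenylsilyloxy)-1β,2β-(isopropylidenedioxy)-5αH-eudesma-3,11-dien-9α-yl acetate
Conditions: Ac2O, 4-(dimethylamino)pyridine, pyridine, 40 °C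
Reagents that add atoms: acetic anhydride, CC(=O)OC(C)=O
Why: Nucleophile-catalysed acetylation of a hindered axial secondary alcohol; mild heating is expected to be needed.

Step 17
Reactants: 27 14-(tert-butyldiphenylsilyloxy)-1β,2β-(isopropylidenedioxy)-5αH-eudesma-3,11-dien-9α-yl acetate
Product: 28 9α-acetoxy-14-(tert-butyldiphenylsilyloxy)-5αH-eudesma-3,11-diene-1β,2β-diol
Conditions: AcOH–H2O (4:1), 40 °C
Reagents that add atoms: none
Why: Acid hydrolysis of the cis-fused isopropylidene acetal; aqueous acetic acid is too weak to ionise the allylic C2–O bond or to cleave the silyl ether or the acetate.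

Step 18
Reactants: 28 9α-acetoxy-14-(tert-butyldiphenylsilyloxy)-5αH-eudesma-3,11-diene-1β,2β-diol
Product: 30 2β,9α-diacetoxy-14-(tert-butyldiphenylsilyloxy)-5αH-eudesma-3,11-dien-1β-ol, via orthoacetate 29 (not isolated)
Conditions: MeC(OMe)3, pyridinium p-toluenesulfonate (cat.), CH2Cl2, rt; then AcOH–H2O (4:1), 0 °C → rt
Reagents that add atoms: trimethyl orthoacetate, CC(OC)(OC)OC; water, O
Why: Orthoester exchange, then kinetic hydrolysis: the hemiorthoester of a cis-fused 1,2-diol collapses to the ester of the axial oxygen. O2 is pseudoaxial (allylic, syn to C14) and O1 equatorial, so the acetate should appear on C2 and the free hydroxyl on C1 without any selective acylation.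

Step 19
Reactants: 30 2β,9α-diacetoxy-14-(tert-butyldiphenylsilyloxy)-5αH-eudesma-3,11-dien-1β-ol
Product: 31 2β,9α-diacetoxy-14-(tert-butyldiphenylsilyloxy)-5αH-eudesma-3,11-dien-1β-yl 3-methylbut-2-enoate
Conditions: 3-methylbut-2-enoic acid, 2,4,6-trichlorobenzoyl chloride, Et3N, THF, rt; then 30, 4-(dimethylamino)pyridine, PhMe, rt
Reagents that add atoms: 3-methylbut-2-enoic acid, CC(C)=CC(=O)O
Why: Yamaguchi esterification through the mixed anhydride, preferred to the acid chloride with amine base because it limits ketene-mediated deconjugation of the senecioyl group. The equatorial C1 hydroxyl is the only free one.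

Step 20
Reactants: 31 2β,9α-diacetoxy-14-(tert-butyldiphenylsilyloxy)-5αH-eudesma-3,11-dien-1β-yl 3-methylbut-2-enoate
Product: 32 (1R,2S,5R,7S,9S,10S)-2β,9α-diacetoxy-14-hydroxy-5αH-eudesma-3,11-dien-1β-yl 3-methylbut-2-enoate (7α-isopropenyl; target)
Conditions: HF·pyridine, pyridine, THF, 0 °C → rt
Reagents that add atoms: none
Why: Fluoride cleavage of the silyl ether under buffered acidic conditions, which should not move the C1 or C9 acyl groups onto the freed C14 hydroxyl and do not touch the enoate or the alkenes.

## Compound list

1 | 4,4-dimethoxybut-1-yne | C#CCC(OC)OC | starting material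
2 | lithium 4,4-dimethoxybut-1-yn-1-ide | [Li]C#CCC(OC)OC | intermediate
3 | 5,5-dimethoxypent-2-yne | CC#CCC(OC)OC | intermediate
4 | chlorobis(cyclopentadienyl)[(2E)-5,5-dimethoxypent-2-en-2-yl]zirconium | C/C(=C\CC(OC)OC)[Zr](Cl)(C1C=CC=C1)C1C=CC=C1 | intermediate
5 | (2E)-2-iodo-5,5-dimethoxypent-2-ene | C/C(I)=C\CC(OC)OC | intermediate
6 | 2-deoxy-L-ribose, (3R,4S)-3,4,5-trihydroxypentanal | O=CC[C@@H](O)[C@@H](O)CO | starting material
7 | 2-deoxy-3,4-O-isopropylidene-L-ribopyranose (anomer mixture) | OC1C[C@@H](OC(C)(C)O2)[C@@H]2CO1 | intermediate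
8 | 2-deoxy-3,4-O-isopropylidene-L-ribono-1,5-lactone | O=C1C[C@@H](OC(C)(C)O2)[C@@H]2CO1 | intermediate
9 | (3R,4S)-5-hydroxy-3,4-(isopropylidenedioxy)-N-methoxy-N-methylpentanamide | CON(C)C(=O)C[C@@H](OC(C)(C)O2)[C@@H]2CO | intermediate
10 | (3R,4R)-3,4-(isopropylidenedioxy)-N-methoxy-N-methyl-5-oxopentanamide | CON(C)C(=O)C[C@@H](OC(C)(C)O2)[C@@H]2C=O | intermediate
11 | [(2Z)-5,5-dimethoxypent-2-en-2-yl]lithium | C/C([Li])=C\CC(OC)OC | intermediate
12 | (3R,4S,5S,6E)-5-hydroxy-3,4-(isopropylidenedioxy)-N,9,9-trimethoxy-N,6-dimethylnon-6-enamide | CON(C)C(=O)C[C@@H](OC(C)(C)O2)[C@@H]2[C@@H](O)/C(C)=C/CC(OC)OC | intermediate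
13 | (5S)-5-C-[(2E)-5,5-dimethoxypent-2-en-2-yl]-2-deoxy-3,4-O-isopropylidene-L-ribono-1,5-lactone (alkenyl group trans to the acetonide) | C1C(=O)O[C@@H](/C(C)=C/CC(OC)OC)[C@H](OC(C)(C)O2)[C@@H]12 | intermediate
14 | lithium enolate of lactone 13 | C1=C(O[Li])O[C@@H](/C(C)=C/CC(OC)OC)[C@H](OC(C)(C)O2)[C@@H]12 | intermediate
15 | 2-C-acetyl derivative of lactone 13 (acetyl on C10; C10 epimers and enol, drawn without configuration there) | CC(=O)C1C(=O)O[C@@H](/C(C)=C/CC(OC)OC)[C@H](OC(C)(C)O2)[C@@H]12 | intermediate
16 | C9 trimethylsilyl enol ether of 15 (C10=C9 geometry mixture) | CC(O[Si](C)(C)C)=C1C(=O)O[C@@H](/C(C)=C/CC(OC)OC)[C@H](OC(C)(C)O2)[C@@H]12 | intermediate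
17 | bis-silyl dienol ether of 15: cyclic trimethylsilyl ketene acetal (C10=C14) bearing a 1-(trimethylsilyloxy)vinyl group on C10 | C=C(O[Si](C)(C)C)C1=C(O[Si](C)(C)C)O[C@@H](/C(C)=C/CC(OC)OC)[C@H](OC(C)(C)O2)[C@@H]12 | intermediate
18 | trimethylsilyl 1β,2β-(isopropylidenedioxy)-5β-(2,2-dimethoxyethyl)-4-methyl-10α-[1-(trimethylsilyloxy)vinyl]cyclohex-3-ene-10β-carboxylate | C=C(O[Si](C)(C)C)[C@@]1(C(=O)O[Si](C)(C)C)[C@H](CC(OC)OC)C(C)=C[C@H](OC(C)(C)O2)[C@@H]12 | intermediate
19 | trimethylsilyl 1β,2β-(isopropylidenedioxy)-7-methoxy-9-oxo-11,12,13-trinor-5αH-eudesm-3-en-14-oate (C7 epimers) | COC1CC(=O)[C@@]2(C(=O)O[Si](C)(C)C)[C@H](C1)C(C)=C[C@H](OC(C)(C)O3)[C@@H]23 | intermediate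
20 | 1β,2β-(isopropylidenedioxy)-7-methoxy-9-oxo-11,12,13-trinor-5αH-eudesm-3-en-14-oic acid (C7 epimers) | COC1CC(=O)[C@@]2(C(=O)O)[C@H](C1)C(C)=C[C@H](OC(C)(C)O3)[C@@H]23 | intermediate
21 | methyl 1β,2β-(isopropylidenedioxy)-7-methoxy-9-oxo-11,12,13-trinor-5αH-eudesm-3-en-14-oate (C7 epimers) | COC1CC(=O)[C@@]2(C(=O)OC)[C@H](C1)C(C)=C[C@H](OC(C)(C)O3)[C@@H]23 | intermediate
22 | methyl 1β,2β-(isopropylidenedioxy)-9-oxo-11,12,13-trinor-5αH-eudesma-3,7-dien-14-oate | C1=CC(=O)[C@@]2(C(=O)OC)[C@H](C1)C(C)=C[C@H](OC(C)(C)O3)[C@@H]23 | intermediate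
23 | methyl 1β,2β-(isopropylidenedioxy)-9-oxo-5αH-eudesma-3,11-dien-14-oate (7α-isopropenyl) | C=C(C)[C@@H]1CC(=O)[C@@]2(C(=O)OC)[C@H](C1)C(C)=C[C@H](OC(C)(C)O3)[C@@H]23 | intermediate
24 | lithium 9α-alkoxide of methyl 9α-hydroxy-1β,2β-(isopropylidenedioxy)-5αH-eudesma-3,11-dien-14-oate | C=C(C)[C@@H]1C[C@H](O[Li])[C@@]2(C(=O)OC)[C@H](C1)C(C)=C[C@H](OC(C)(C)O3)[C@@H]23 | intermediate
25 | 1β,2β-(isopropylidenedioxy)-5αH-eudesma-3,11-diene-9α,14-diol (7α-isopropenyl) | C=C(C)[C@@H]1C[C@H](O)[C@@]2(CO)[C@H](C1)C(C)=C[C@H](OC(C)(C)O3)[C@@H]23 | intermediate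
26 | 14-(tert-butyldiphenylsilyloxy)-1β,2β-(isopropylidenedioxy)-5αH-eudesma-3,11-dien-9α-ol | C=C(C)[C@@H]1C[C@H](O)[C@@]2(CO[Si](c4ccccc4)(c4ccccc4)C(C)(C)C)[C@H](C1)C(C)=C[C@H](OC(C)(C)O3)[C@@H]23 | intermediate
27 | 14-(tert-butyldiphenylsilyloxy)-1β,2β-(isopropylidenedioxy)-5αH-eudesma-3,11-dien-9α-yl acetate | C=C(C)[C@@H]1C[C@H](OC(C)=O)[C@@]2(CO[Si](c4ccccc4)(c4ccccc4)C(C)(C)C)[C@H](C1)C(C)=C[C@H](OC(C)(C)O3)[C@@H]23 | intermediate
28 | 9α-acetoxy-14-(tert-butyldiphenylsilyloxy)-5αH-eudesma-3,11-diene-1β,2β-diol | C=C(C)[C@@H]1C[C@H](OC(C)=O)[C@@]2(CO[Si](c3ccccc3)(c3ccccc3)C(C)(C)C)[C@H](C1)C(C)=C[C@H](O)[C@@H]2O | intermediate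
29 | 1β,2β-O-(1-methoxyethylidene) derivative of 28 (cyclic orthoacetate) | C=C(C)[C@@H]1C[C@H](OC(C)=O)[C@@]2(CO[Si](c4ccccc4)(c4ccccc4)C(C)(C)C)[C@H](C1)C(C)=C[C@H](OC(C)(OC)O3)[C@@H]23 | intermediate
30 | 2β,9α-diacetoxy-14-(tert-butyldiphenylsilyloxy)-5αH-eudesma-3,11-dien-1β-ol | C=C(C)[C@@H]1C[C@H](OC(C)=O)[C@@]2(CO[Si](c3ccccc3)(c3ccccc3)C(C)(C)C)[C@H](C1)C(C)=C[C@H](OC(C)=O)[C@@H]2O | intermediate
31 | 2β,9α-diacetoxy-14-(tert-butyldiphenylsilyloxy)-5αH-eudesma-3,11-dien-1β-yl 3-methylbut-2-enoate | C=C(C)[C@@H]1C[C@H](OC(C)=O)[C@@]2(CO[Si](c3ccccc3)(c3ccccc3)C(C)(C)C)[C@H](C1)C(C)=C[C@H](OC(C)=O)[C@@H]2OC(=O)C=C(C)C | intermediate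
32 | (1R,2S,5R,7S,9S,10S)-2β,9α-diacetoxy-14-hydroxy-5αH-eudesma-3,11-dien-1β-yl 3-methylbut-2-enoate (7α-isopropenyl) | C=C(C)[C@@H]1C[C@H](OC(C)=O)[C@@]2(CO)[C@H](C1)C(C)=C[C@H](OC(C)=O)[C@@H]2OC(=O)C=C(C)C | target

## Step count and risks

Total: 20 steps. Longest linear sequence: 18 steps (steps 3–20, from 6); the alkyne branch (steps 1 and 2) joins at step 7.

**Step 10 (key step).** The lithium dienolate may lose the C1 oxygen by β-elimination before it is silylated, γ-deprotonation may be incomplete, or the electron-rich bis-silyl diene may decay faster than the boat rearrangement proceeds. The fallback sets out from 13 and comes back at 21; it runs the ring contraction on the unsubstituted lactone and adds the acetyl group afterwards. LiN(i-Pr)2 and t-BuMe2SiCl with HMPA at −78 °C give the tert-butyldimethylsilyl ketene acetal F1, which on heating in toluene contracts through the same boat to the 10α-H silyl ester F2. K2CO3 in MeOH, then MeI, give the methyl ester F3. LiN(i-Pr)2 and AcCl at −78 °C acylate C10 on the α face, anti to both the C5 arm and O1, to give the β-keto ester F4. Me3SiOTf and Et3N give the silyl enol ether F5, which under the Me3SiOTf conditions of step 11 closes to 21.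

**Step 9.** The lactone enolate may eliminate the β-oxygen at C1, or be acylated on oxygen, or the base may consume the acid chloride. The fallback sets out from 13 and comes back at 15; it replaces acylation by an aldol reaction that traps the enolate within seconds. LiN(i-Pr)2 (1.05 equiv) at −78 °C followed at once by acetaldehyde gives the 2-C-(1-hydroxyethyl) lactone F6, and Dess–Martin oxidation gives 15.

**Step 7.** Facial selectivity may be poor if lithium chelation by the amide carbonyl or the acetonide oxygens competes with the Felkin–Anh mode, and some alkenyllithium may attack the amide. The fallback sets out from the C3-epimer mixture of 12 and comes back at 12; it replaces substrate control by reagent control. Dess–Martin oxidation gives the enone amide F7. Corey–Bakshi–Shibata reduction with (S)-1-methyl-3,3-diphenyltetrahydro-1H,3H-pyrrolo[1,2-c][1,3,2]oxazaborole and catecholborane, with the 2-methylalkenyl group acting as the large substituent, should return the 3S alcohol 12.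

**Step 14.** Hydride may reach C9 from the wrong face, since the equatorial approach is itself hindered by the axial C14 ester and the peri O1, and the β-alkoxy ester may open by retro-aldol cleavage during the second reduction. The fallback sets out from 22 and comes back at 25; it reduces C14 first and lets O14 direct the C9 reduction.
- Copper-catalysed addition of CH2=C(CH3)MgBr to 22 in the presence of Me3SiCl gives the C9 silyl enol ether ester F8.
- i-Bu2AlH at −78 °C reduces the ester to the silyl enol ether alcohol F9.
- Aqueous citric acid releases the 14-hydroxy-9-ketone F10; base is avoided because F10 can lose formaldehyde by retro-aldol reaction.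
- Evans–Saksena reduction with Me4NBH(OAc)3 in MeCN–AcOH delivers hydride from the boron bound to O14 on the β face and gives the 9α-alcohol 25.

**Step 19 (with step 18).** Under amine and 4-(dimethylamino)pyridine the C2 acetyl group may migrate to O1 before the hindered C1 hydroxyl is acylated, and the senecioyl unit may deconjugate. The fallback sets out from 28 and comes back at 31; it reverses the order of the two acylations. Bu2SnO in refluxing toluene gives the dibutylstannylene acetal F11. 3-Methylbut-2-enoyl chloride then acylates the equatorial oxygen to give the 1β-senecioate 2β-alcohol F12, and Ac2O with 4-(dimethylamino)pyridine gives 31.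

## Further compounds

F1 | step 10 | tert-butyldimethylsilyl ketene acetal of lactone 13 | C1=C(O[Si](C)(C)C(C)(C)C)O[C@@H](/C(C)=C/CC(OC)OC)[C@H](OC(C)(C)O2)[C@@H]12
F2 | step 10 | tert-butyldimethylsilyl 1β,2β-(isopropylidenedioxy)-5β-(2,2-dimethoxyethyl)-4-methylcyclohex-3-ene-10β-carboxylate (10α-H) | CC(C)(C)[Si](C)(C)OC(=O)[C@@H]1[C@H](CC(OC)OC)C(C)=C[C@H](OC(C)(C)O2)[C@@H]12
F3 | step 10 | methyl 1β,2β-(isopropylidenedioxy)-5β-(2,2-dimethoxyethyl)-4-methylcyclohex-3-ene-10β-carboxylate (10α-H) | COC(=O)[C@@H]1[C@H](CC(OC)OC)C(C)=C[C@H](OC(C)(C)O2)[C@@H]12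
F4 | step 10 | methyl 10α-acetyl-1β,2β-(isopropylidenedioxy)-5β-(2,2-dimethoxyethyl)-4-methylcyclohex-3-ene-10β-carboxylate | CC(=O)[C@@]1(C(=O)OC)[C@H](CC(OC)OC)C(C)=C[C@H](OC(C)(C)O2)[C@@H]12
F5 | step 10 | methyl 1β,2β-(isopropylidenedioxy)-5β-(2,2-dimethoxyethyl)-4-methyl-10α-[1-(trimethylsilyloxy)vinyl]cyclohex-3-ene-10β-carboxylate | C=C(O[Si](C)(C)C)[C@@]1(C(=O)OC)[C@H](CC(OC)OC)C(C)=C[C@H](OC(C)(C)O2)[C@@H]12
F6 | step 9 | 2-C-(1-hydroxyethyl) derivative of lactone 13 (isomer mixture at C9 and C10) | CC(O)C1C(=O)O[C@@H](/C(C)=C/CC(OC)OC)[C@H](OC(C)(C)O2)[C@@H]12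
F7 | step 7 | (3R,4R,6E)-3,4-(isopropylidenedioxy)-N,9,9-trimethoxy-N,6-dimethyl-5-oxonon-6-enamide | CON(C)C(=O)C[C@@H](OC(C)(C)O2)[C@@H]2C(=O)/C(C)=C/CC(OC)OC
F8 | step 14 | methyl 1β,2β-(isopropylidenedioxy)-9-(trimethylsilyloxy)-5αH-eudesma-3,8,11-trien-14-oate (7α-isopropenyl) | C=C(C)[C@@H]1C=C(O[Si](C)(C)C)[C@@]2(C(=O)OC)[C@H](C1)C(C)=C[C@H](OC(C)(C)O3)[C@@H]23
F9 | step 14 | 1β,2β-(isopropylidenedioxy)-9-(trimethylsilyloxy)-5αH-eudesma-3,8,11-trien-14-ol | C=C(C)[C@@H]1C=C(O[Si](C)(C)C)[C@@]2(CO)[C@H](C1)C(C)=C[C@H](OC(C)(C)O3)[C@@H]23
F10 | step 14 | 14-hydroxy-1β,2β-(isopropylidenedioxy)-5αH-eudesma-3,11-dien-9-one | C=C(C)[C@@H]1CC(=O)[C@@]2(CO)[C@H](C1)C(C)=C[C@H](OC(C)(C)O3)[C@@H]23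
F11 | step 19 | 1β,2β-O-(dibutylstannylene) derivative of 28 | C=C(C)[C@@H]1C[C@H](OC(C)=O)[C@@]2(CO[Si](c4ccccc4)(c4ccccc4)C(C)(C)C)[C@H](C1)C(C)=C[C@H](O[Sn](CCCC)(CCCC)O3)[C@@H]23
F12 | step 19 | 9α-acetoxy-14-(tert-butyldiphenylsilyloxy)-2β-hydroxy-5αH-eudesma-3,11-dien-1β-yl 3-methylbut-2-enoate | C=C(C)[C@@H]1C[C@H](OC(C)=O)[C@@]2(CO[Si](c3ccccc3)(c3ccccc3)C(C)(C)C)[C@H](C1)C(C)=C[C@H](O)[C@@H]2OC(=O)C=C(C)C
A1 | alternative 1 | methyl 1,4-benzoquinone-2-carboxylate | COC(=O)C1=CC(=O)C=CC1=O
A2 | alternative 1 | (E)-1-(tert-butyldimethylsilyloxy)buta-1,3-diene | C=C/C=C/O[Si](C)(C)C(C)(C)C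
A3 | alternative 1 | cis-fused endo adduct with C10 ester, C9 silyloxy group, C1 and C4 ketones | C1=C[C@H](O[Si](C)(C)C(C)(C)C)[C@@]2(C(=O)OC)[C@@H](C1)C(=O)C=CC2=O
A4 | alternative 2 | methyl (7E,9E)-10-(tert-butyldimethylsilyloxy)-2-[(dimethylphenylsilyl)methylidene]-8-methyl-3-oxodeca-7,9-dienoate | COC(=O)C(=C[Si](C)(C)c1ccccc1)C(=O)CCC/C=C(C)/C=C/O[Si](C)(C)C(C)(C)C
A5 | alternative 2 | trans-fused octalin β-keto ester with C1 dimethylphenylsilyl, C2 silyloxy and C3=C4 | C1CC(=O)[C@@]2(C(=O)OC)[C@H](C1)C(C)=C[C@H](O[Si](C)(C)C(C)(C)C)[C@@H]2[Si](C)(C)c1ccccc1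
A6 | alternative 3 | ring B dialdehyde: C10 formyl (C1) and 4-methoxybenzyloxymethyl (C14), C5 (Z)-enal arm, 9-silyloxy, 7-isopropenyl | C=C(C)[C@@H]1C[C@H](O[Si](C)(C)C(C)(C)C)[C@@](C=O)(COCc2ccc(OC)cc2)[C@H](C1)/C(C)=C\C=O
A7 | alternative 3 | trans-fused decalin cis-1,2-diol with C3=C4, 9-silyloxy and 14-(4-methoxybenzyloxy) groups | C=C(C)[C@@H]1C[C@H](O[Si](C)(C)C(C)(C)C)[C@@]2(COCc3ccc(OC)cc3)[C@H](C1)C(C)=C[C@H](O)[C@@H]2O
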